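**Plan**
1. Retrosynthetic cuts: the C3–O acyl bond (Mitsunobu with the dienoic acid), C7=C11 (acetone aldol, dehydration kept for last), the C3–O bond (oxidation of the extended enol ether), then the two ring A bonds C4–C5 and C1=C2 together.
2. Enabling feature (eremophilane numbering): ring A meets the ring B enone C8(=O)–C9=C10 only at C5, the γ-carbon, and at C1, the carbon on the β-position C10. These are the two vinylogous donor sites of 3,4-dimethylcyclohexenone, and C2–C3–C4(C15) is crotonaldehyde (C4 acceptor, C2 carbonyl).
3. Forward order: ring B from 3,4-dimethylanisole (Birch reduction, β,γ-enone, ring silyl dienol ether); ring A closed in one flask; C7 aldol; C3 oxygenation; esterification; dehydration. The acid is made from (S)-2-methylbutan-1-ol by oxidation, vinylogous olefination and saponification.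
4. Stereochemistry: C4 from the enal face left open by the imidazolidinone, C5 from the topicity of the same addition, C3 from α-face oxidation followed by inversion, C6′ from the chiral pool.

Key step: step 4

Remark: the SMILES fixes 3S,4R,5R, with the ester oxygen and both ring methyl groups on one face (called β here), and 6S in the acyl chain. The C7 centre made by the acetone aldol is carried as an epimer mixture and is erased in the last step.

Step 1
Reactants: 1 3,4-dimethylanisole
Product: 2 1-methoxy-4,5-dimethylcyclohexa-1,4-diene
Conditions: Li, liquid NH3, THF, t-BuOH, −78 to −33 °C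
Reagents that add atoms: none
Why: Birch reduction of an alkylated anisole protonates the unsubstituted ortho and meta carbons, so the methoxy group and both methyl groups stay on the two remaining alkenes.

Step 2
Reactants: 2 1-methoxy-4,5-dimethylcyclohexa-1,4-diene
Product: 3 3,4-dimethylcyclohex-3-en-1-one
Conditions: oxalic acid (cat.), THF–H2O, rt
Reagents that add atoms: water, O
Why: Enol ether hydrolysis with a weak acid stops at the β,γ-unsaturated ketone, helped by the tetrasubstituted alkene having little drive to move into conjugation.

Step 3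
Reactants: 3 3,4-dimethylcyclohex-3-en-1-one
Product: 4 tert-butyl[(3,4-dimethylcyclohexa-1,3-dien-1-yl)oxy]dimethylsilane
Conditions: TBSOTf, Et3N, CH2Cl2, 0 °C
Reagents that add atoms: TBSOTf, CC(C)(C)[Si](C)(C)OS(=O)(=O)C(F)(F)F
Why: Soft enolisation (silyl triflate and tertiary amine) removes a C2 proton, the only kind that is both α to the carbonyl and allylic, so the linear ring dienol ether should form free of the cross-conjugated and exocyclic isomers that silylation of the conjugated enone could give.

Step 4
Reactants: 4 tert-butyl[(3,4-dimethylcyclohexa-1,3-dien-1-yl)oxy]dimethylsilane; 5 (E)-crotonaldehyde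
Product: 7 (4aR,5S)-4a,5-dimethyl-4,4a,5,6-tetrahydronaphthalen-2(3H)-one, via keto aldehyde 6 (not isolated)
Conditions: 5 (3 equiv), (2R,5R)-5-benzyl-2-tert-butyl-3-methylimidazolidin-4-one (20 mol %), 2,4-dinitrobenzoic acid (20 mol %), CH2Cl2–H2O, −40 °C; evaporate excess 5; pyrrolidine (30 mol %), AcOH (30 mol %), toluene, 60 °C
Reagents that add atoms: none
Why: Proposed new method: the imidazolidinone condenses with 5 to an (E)-iminium ion whose Re face at the β-carbon is covered by the benzyl and tert-butyl groups, the γ-terminus C5 of 4 attacks the open Si face through an extended transition state (C4–C5 bond), and water takes up the silyl group and hydrolyses the enamine to keto aldehyde 6. In the second stage pyrrolidinium acetate turns the enone of 6 into its dienamine, which can only be the exocyclic one because C5 is now quaternary, its CH2 terminus C1 adds to the aldehyde carbon C2 in a 6-(enolendo)-exo-trig closure of ring A, and loss of water with hydrolysis gives the linear dienone 7. The closest known reactions are iminium-catalysed vinylogous Mukaiyama–Michael additions of 5-substituted 2-silyloxyfurans to enals, which also build a γ-quaternary centre, and amine- or base-mediated vinylogous aldol condensations of 3-methylcyclohexenones, but neither has been shown with a carbocyclic, fully substituted dienol ether or joined in one flask. C4 (S in 7) follows from the catalyst-controlled enal face, and C5 (R) from the relative topicity, where an antiperiplanar arrangement of the iminium chain and the C5–C10 bond should put the enal methyl over the ring between C6 and C10 instead of between the two in-plane methyl groups on C5 and C10, which places the C4 and C5 methyl groups cis. The step needs γ- over α-attack, which the bulky TBS group next to C9 and the large terminal coefficient of silyl dienol ethers should secure. Aldol closures through C9 or C7 give bicyclo[3.3.1] aldols that could dehydrate only to bridgehead alkenes and therefore revert, and any [4+2]-type adduct of the first stage reopens to 6 by retro-aldol cleavage once desilylated, so the material should drain to 7.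

Step 5
Reactants: 7 (4aR,5S)-4a,5-dimethyl-4,4a,5,6-tetrahydronaphthalen-2(3H)-one; 8 acetone
Product: 9 (4S,5R)-11-hydroxyeremophila-1,9-dien-8-one (7 bearing C(CH3)2OH at C7; C7 epimers)
Conditions: LDA, THF, −78 °C; ZnCl2; 8, −78 to −40 °C
Reagents that add atoms: none
Why: Kinetic deprotonation of a linear dienone with LDA takes place at the α′-carbon C7, and the zinc-modified directed aldol addition to acetone is the established entry to the eremophilane C7 side chain, the new C7 centre being of no consequence.

Step 6
Reactants: 9 (4S,5R)-11-hydroxyeremophila-1,9-dien-8-one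
Product: 10 (4S,5R)-8,11-bis(triethylsilyloxy)eremophila-1(10),2,8-triene
Conditions: TESOTf (3 equiv), Et3N, CH2Cl2, 0 °C to rt
Reagents that add atoms: TESOTf, CC[Si](CC)(CC)OS(=O)(=O)C(F)(F)F
Why: Soft enolisation gives the fully linear silyl trienol ether by loss of an ε-proton from C3, as in enol ether and enol ester formation from steroidal 4,6-dien-3-ones, because the competing C7 proton is tertiary and buried beside the side chain, whose tertiary alcohol is capped at the same time.

Step 7
Reactants: 10 (4S,5R)-8,11-bis(triethylsilyloxy)eremophila-1(10),2,8-triene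
Product: 12 (3R,4R,5R)-3,11-dihydroxyeremophila-1,9-dien-8-one, via hydroxy dienone TES ether 11 (not isolated)
Conditions: mCPBA (1.0 equiv), CH2Cl2, −40 °C; then AcOH–THF–H2O, rt
Reagents that add atoms: mCPBA, O=C(OO)c1cccc(Cl)c1
Why: Proposed new method: in this doubly vinylogous Rubottom oxidation the peracid should attack the terminal, least hindered C2=C3 alkene at C3, the push of the silyloxy group through the triene opens the epoxide to the conjugated dienone with oxygen left on C3, and approach from the α face anti to the C4 and C5 methyl groups sets 3R; the closest known reaction is the γ-hydroxylation of silyl dienol ethers of cyclic enones with peracids, and aqueous acetic acid then frees the tertiary alcohol.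

Step 8
Reactants: 13 (S)-2-methylbutan-1-ol
Product: 14 (S)-2-methylbutanal
Conditions: TEMPO (cat.), KBr (cat.), aq. NaOCl (pH 9.5), CH2Cl2, 0 °C
Reagents that add atoms: none
Why: The TEMPO–hypochlorite oxidation stops at the aldehyde within minutes under mild two-phase conditions and is the established way to obtain this α-branched aldehyde without racemisation.

Step 9
Reactants: 14 (S)-2-methylbutanal; 15 triethyl (E)-4-phosphonocrotonate
Product: 16 ethyl (2E,4E,6S)-6-methylocta-2,4-dienoate
Conditions: LiHMDS, THF, −78 to 0 °C
Reagents that add atoms: none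
Why: The vinylogous Horner–Wadsworth–Emmons reaction of the lithiated phosphonocrotonate is E-selective for the new alkene and keeps the existing one E, while the low temperature protects the α-stereocentre of 14.

Step 10
Reactants: 16 ethyl (2E,4E,6S)-6-methylocta-2,4-dienoate
Product: 17 (2E,4E,6S)-6-methylocta-2,4-dienoic acid
Conditions: LiOH, THF–MeOH–H2O, rt; then 1 M HCl
Reagents that add atoms: lithium hydroxide, [Li+].[OH-]
Why: Saponification of an unhindered ethyl ester leaves the diene geometry and the remote allylic stereocentre untouched.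

Step 11
Reactants: 12 (3R,4R,5R)-3,11-dihydroxyeremophila-1,9-dien-8-one; 17 (2E,4E,6S)-6-methylocta-2,4-dienoic acid
Product: 18 (3S,4R,5R)-11-hydroxy-8-oxoeremophila-1,9-dien-3-yl (2E,4E,6S)-6-methylocta-2,4-dienoate
Conditions: PPh3, DIAD, toluene, 0 °C to rt
Reagents that add atoms: none
Why: The Mitsunobu reaction activates only the secondary allylic alcohol (the tertiary one is inert) and the carboxylate displaces it by SN2 with inversion to 3S, anti elimination being blocked because the only C4 hydrogen is cis to the leaving group and SN2′ attack at C1 being disfavoured because it would break the dienone conjugation.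

Step 12
Reactants: 18 (3S,4R,5R)-11-hydroxy-8-oxoeremophila-1,9-dien-3-yl (2E,4E,6S)-6-methylocta-2,4-dienoate
Product: 20 (3S,4R,5R)-8-oxoeremophila-1,9,7(11)-trien-3-yl (2E,4E,6S)-6-methylocta-2,4-dienoate (CNP0215744.1), via tertiary mesylate 19 (not isolated)
Conditions: MsCl, Et3N, CH2Cl2, 0 °C to rt
Reagents that add atoms: none
Why: Mesylation of the tertiary aldol and E1cB loss of mesylate through enolisation at C7 is a standard aldol dehydration that gives the conjugated tetrasubstituted C7=C11 alkene under amine conditions too mild to disturb the ester or the C3 hydrogen.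

**Compound list**
1 | 3,4-dimethylanisole | COc1ccc(C)c(C)c1 | starting material
2 | 1-methoxy-4,5-dimethylcyclohexa-1,4-diene | COC1=CCC(C)=C(C)C1 | intermediate
3 | 3,4-dimethylcyclohex-3-en-1-one | O=C1CCC(C)=C(C)C1 | intermediate
4 | tert-butyl[(3,4-dimethylcyclohexa-1,3-dien-1-yl)oxy]dimethylsilane | CC1=C(C)CCC(O[Si](C)(C)C(C)(C)C)=C1 | intermediate
5 | (E)-crotonaldehyde | C/C=C/C=O | starting material
6 | (3S)-3-[(1R)-1,2-dimethyl-4-oxocyclohex-2-en-1-yl]butanal (formed and consumed in step 4) | CC1=CC(=O)CC[C@]1(C)[C@@H](C)CC=O | intermediate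
7 | (4aR,5S)-4a,5-dimethyl-4,4a,5,6-tetrahydronaphthalen-2(3H)-one | C1C=CC2=CC(=O)CC[C@]2(C)[C@H]1C | intermediate
8 | acetone | CC(C)=O | starting material
9 | (4S,5R)-11-hydroxyeremophila-1,9-dien-8-one, C7 epimers | C1C=CC2=CC(=O)C(C(C)(C)O)C[C@]2(C)[C@H]1C | intermediate
10 | (4S,5R)-8,11-bis(triethylsilyloxy)eremophila-1(10),2,8-triene, C7 epimers | C1=CC=C2C=C(O[Si](CC)(CC)CC)C(C(C)(C)O[Si](CC)(CC)CC)C[C@]2(C)[C@H]1C | intermediate
11 | (3R,4R,5R)-3-hydroxy-11-(triethylsilyloxy)eremophila-1,9-dien-8-one (formed and consumed in step 7) | O[C@@H]1C=CC2=CC(=O)C(C(C)(C)O[Si](CC)(CC)CC)C[C@]2(C)[C@H]1C | intermediate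
12 | (3R,4R,5R)-3,11-dihydroxyeremophila-1,9-dien-8-one, C7 epimers | O[C@@H]1C=CC2=CC(=O)C(C(C)(C)O)C[C@]2(C)[C@H]1C | intermediate
13 | (S)-2-methylbutan-1-ol | CC[C@H](C)CO | starting material
14 | (S)-2-methylbutanal | CC[C@H](C)C=O | intermediate
15 | triethyl (E)-4-phosphonocrotonate | CCOC(=O)/C=C/CP(=O)(OCC)OCC | starting material
16 | ethyl (2E,4E,6S)-6-methylocta-2,4-dienoate | CC[C@H](C)/C=C/C=C/C(=O)OCC | intermediate
17 | (2E,4E,6S)-6-methylocta-2,4-dienoic acid | CC[C@H](C)/C=C/C=C/C(=O)O | intermediate
18 | (3S,4R,5R)-11-hydroxy-8-oxoeremophila-1,9-dien-3-yl (2E,4E,6S)-6-methylocta-2,4-dienoate, C7 epimers | CC[C@H](C)/C=C/C=C/C(=O)O[C@H]1C=CC2=CC(=O)C(C(C)(C)O)C[C@]2(C)[C@H]1C | intermediate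
19 | (3S,4R,5R)-11-(methylsulfonyloxy)-8-oxoeremophila-1,9-dien-3-yl (2E,4E,6S)-6-methylocta-2,4-dienoate (formed and consumed in step 12) | CC[C@H](C)/C=C/C=C/C(=O)O[C@H]1C=CC2=CC(=O)C(C(C)(C)OS(C)(=O)=O)C[C@]2(C)[C@H]1C | intermediate
20 | (3S,4R,5R)-8-oxoeremophila-1,9,7(11)-trien-3-yl (2E,4E,6S)-6-methylocta-2,4-dienoate | CC[C@H](C)/C=C/C=C/C(=O)O[C@H]1C=CC2=CC(=O)C(=C(C)C)C[C@]2(C)[C@H]1C | target

**Step count**
- Total steps: 12.
- Longest linear sequence: 9 (steps 1–7, 11, 12).

**Steps most likely to fail**

**Step 4.**
- What may go wrong: attack of the diene through its unhindered α-carbon C9, the wrong relative topicity at C5 (methyl groups ending up trans), or protodesilylation outrunning a slow attack at the fully substituted terminus.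
- The fallback uses known chemistry and annulates ring B onto a preformed ring A by Robinson annulation. It sets out from 5 and returns at 7.
- Iminium-catalysed Michael addition of tert-butyl acetoacetate to 5 with (R)-2-[diphenyl(trimethylsilyloxy)methyl]pyrrolidine should give tert-butyl (3S)-2-acetyl-3-methyl-5-oxopentanoate F1.
- TsOH in warm toluene closes it by aldol condensation to tert-butyl (6S)-6-methyl-2-oxocyclohex-3-ene-1-carboxylate F2. This loses isobutene and carbon dioxide in the same flask to give (5S)-5-methylcyclohex-2-en-1-one F3.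
- Kinetic α′-methylation (LDA, MeI, THF, −78 °C) leads to (5S)-5,6-dimethylcyclohex-2-en-1-one F4.
- A second kinetic deprotonation at C6 and Michael addition to 3-(trimethylsilyl)but-3-en-2-one, anti to the C5 methyl group, gives (5S,6R)-5,6-dimethyl-6-[3-oxo-2-(trimethylsilyl)butyl]cyclohex-2-en-1-one F5.
- KOH in MeOH removes silicon to give (5S,6R)-5,6-dimethyl-6-(3-oxobutyl)cyclohex-2-en-1-one F6 and closes ring B by aldol condensation onto the ring carbonyl. This gives 7 with the cis-dimethyl pattern set by substrate control.

**Step 7.**
- What may go wrong: oxidation at the inner positions C9 or C1 of the triene, or acid hydrolysis of the enol ether back to the dienone before oxygen transfer.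
- The fallback uses known chemistry, direct C–H oxidation followed by hydride delivery. It sets out from 9 and returns at 18.
- C3 is the only allylic methylene of 9. Radical allylic oxidation with Rh2(cap)4 (dirhodium tetracaprolactamate) and aqueous t-BuOOH, the method that turns enones into enediones, should give (4R,5R)-11-hydroxyeremophila-1,9-diene-3,8-dione F7.
- Luche reduction (NaBH4, CeCl3·7H2O, MeOH, −78 °C) should select the C3 carbonyl, since C8 is screened by the C7 side chain. Hydride should arrive from the α face, away from the syn-axial C5 methyl group, to give (3S,4R,5R)-3,11-dihydroxyeremophila-1,9-dien-8-one F8.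
- Steglich esterification with 17 (EDC·HCl, DMAP, CH2Cl2) proceeds with retention and reaches 18, so steps 6, 7 and 11 are replaced.

**Step 11.**
- What may go wrong: slow displacement of the bulky oxyphosphonium group beside the C4 methyl and under the C5 methyl by a weakly acidic dienoic acid, so that acyl transfer with retention or loss of the activated alcohol takes over.
- The fallback separates activation from displacement and moves the dehydration forward. It sets out from 12 and returns at 20.
- Methanesulfonic anhydride and Et3N in CH2Cl2 convert both hydroxyl groups into (3R,4R,5R)-8-oxoeremophila-1,9-diene-3,11-diyl dimethanesulfonate F9.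
- The tertiary β-mesyloxy ketone of F9 eliminates in the flask to give (3R,4R,5R)-8-oxoeremophila-1,9,7(11)-trien-3-yl methanesulfonate F10.
- Cesium (2E,4E,6S)-6-methylocta-2,4-dienoate F11, made from 17 and Cs2CO3, then displaces the small sulfonate in DMF by SN2 with inversion. This gives 20 directly and makes step 12 unnecessary.

**Further compounds**
F1 | step 4 | tert-butyl (3S)-2-acetyl-3-methyl-5-oxopentanoate | CC(=O)C(C(=O)OC(C)(C)C)[C@@H](C)CC=O
F2 | step 4 | tert-butyl (6S)-6-methyl-2-oxocyclohex-3-ene-1-carboxylate | C1C=CC(=O)C(C(=O)OC(C)(C)C)[C@H]1C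
F3 | step 4 | (5S)-5-methylcyclohex-2-en-1-one | C1C=CC(=O)C[C@H]1C
F4 | step 4 | (5S)-5,6-dimethylcyclohex-2-en-1-one | C1C=CC(=O)C(C)[C@H]1C
F5 | step 4 | (5S,6R)-5,6-dimethyl-6-[3-oxo-2-(trimethylsilyl)butyl]cyclohex-2-en-1-one | C1C=CC(=O)[C@](C)(CC(C(C)=O)[Si](C)(C)C)[C@H]1C
F6 | step 4 | (5S,6R)-5,6-dimethyl-6-(3-oxobutyl)cyclohex-2-en-1-one | C1C=CC(=O)[C@](C)(CCC(C)=O)[C@H]1C
F7 | step 7 | (4R,5R)-11-hydroxyeremophila-1,9-diene-3,8-dione | O=C1C=CC2=CC(=O)C(C(C)(C)O)C[C@]2(C)[C@H]1C
F8 | step 7 | (3S,4R,5R)-3,11-dihydroxyeremophila-1,9-dien-8-one | O[C@H]1C=CC2=CC(=O)C(C(C)(C)O)C[C@]2(C)[C@H]1C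
F9 | step 11 | (3R,4R,5R)-8-oxoeremophila-1,9-diene-3,11-diyl dimethanesulfonate | CS(=O)(=O)O[C@@H]1C=CC2=CC(=O)C(C(C)(C)OS(C)(=O)=O)C[C@]2(C)[C@H]1C
F10 | step 11 | (3R,4R,5R)-8-oxoeremophila-1,9,7(11)-trien-3-yl methanesulfonate | CS(=O)(=O)O[C@@H]1C=CC2=CC(=O)C(=C(C)C)C[C@]2(C)[C@H]1C
F11 | step 11 | cesium (2E,4E,6S)-6-methylocta-2,4-dienoate | CC[C@H](C)/C=C/C=C/C(=O)[O-].[Cs+]
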